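**Plan**

1. Retrosynthesis: the sulfate and the three free phenols are unmasked last; the C11–aryl bond is cut to an aryllithium and the C11 aldehyde 14 (benzylic oxygen removed by radical deoxygenation); the Δ2 alkene left by the key step is hydrogenated.
2. Central cut: C1–C2 of ring A together with C9–C10 of ring B, which opens the decalin to the acyclic 1,5-enyne 10 that carries only the C5 stereocenter.
3. Enyne 10 goes back to nerol: C4–C5 by an Ireland–Claisen rearrangement of the 8-hydroxyneryl isobutyrate, C2 by one-carbon alkyne homologation of the C3 aldehyde.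
4. Forward order: nerol chain → quaternary C4 and stereocenter C5 → alkyne → ring A, then ring B, in one gold-catalysed operation → aryl group on C11 → sulfate.
5. Stereochemistry: C5 from the chiral boron ketene acetal in the Claisen step; C10 (trans ring fusion) from C5, and C9 (C11 axial, α) from the Z-alkene of nerol, both in the cascade.
6. Enabling feature: C1 and C2 are the two unsubstituted methylenes of ring A between quaternary C4 and C10, so an ethynyl group on C4 and an isopropenyl group on C5 form a 1,5-enyne whose 6-endo closure leaves a methyl-stabilized cation at C10, exactly where ring B (C9–C10) has to close.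

Key step: step 8

Numbering remark: drimane numbering is used for the decalin (C11 on C9, C12 on C8, C13 and C14 on C4, C15 on C10); all bicyclic compounds have 5α-H, 10β-CH3 and 9β-H (C11 on the α face).
Assumption (sense of induction): the (4S,5S)-diazaborolidine is taken to give the (3R)-acid 7; if the opposite sense is found, the (4R,5R)-reagent is used and nothing else changes.
Assumption (form of the target): the aryl hydrogen sulfate is released as its ammonium salt and is shown in the protonated form obtained on cold acidic ion exchange.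

**Route**

Step 1
Reactants: 1 nerol
Product: 2 tert-butyl{[(2Z)-3,7-dimethylocta-2,6-dien-1-yl]oxy}diphenylsilane
Conditions: t-BuPh2SiCl, imidazole, DMF, 0 → 23 °C
Reagents that add atoms: tert-butyl(chloro)diphenylsilane, CC(C)(C)[Si](Cl)(c1ccccc1)c1ccccc1
Why: Routine silylation of a primary allylic alcohol; the bulky silyl ether should survive the oxidant, hydride, base and gold catalyst used later and leaves the Z-alkene untouched.

Step 2
Reactants: 2 tert-butyl{[(2Z)-3,7-dimethylocta-2,6-dien-1-yl]oxy}diphenylsilane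
Product: 3 (2E,6Z)-8-{[tert-butyl(diphenyl)silyl]oxy}-2,6-dimethylocta-2,6-dien-1-ol
Conditions: SeO2 (cat.), t-BuOOH, salicylic acid (cat.), CH2Cl2, 0 → 23 °C
Reagents that add atoms: tert-butyl hydroperoxide, CC(C)(C)OO
Why: SeO2 allylic oxidation (ene reaction, then [2,3]-shift) should attack the more electron-rich terminal trisubstituted alkene at its E-methyl group and give the E-configured primary allylic alcohol.

Step 3
Reactants: 3 (2E,6Z)-8-{[tert-butyl(diphenyl)silyl]oxy}-2,6-dimethylocta-2,6-dien-1-ol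
Product: 4 (2E,6Z)-8-{[tert-butyl(diphenyl)silyl]oxy}-2,6-dimethylocta-2,6-dien-1-yl 2-methylpropanoate
Conditions: i-PrCOCl, Et3N, DMAP (cat.), CH2Cl2, 0 °C
Reagents that add atoms: 2-methylpropanoyl chloride, CC(C)C(Cl)=O
Why: DMAP-catalysed acylation of an unhindered primary alcohol installs the isobutyrate that will become C3, C4 and the two C4 methyl groups.

Step 4
Reactants: 4 (2E,6Z)-8-{[tert-butyl(diphenyl)silyl]oxy}-2,6-dimethylocta-2,6-dien-1-yl 2-methylpropanoate
Product: 7 (3R,6Z)-8-{[tert-butyl(diphenyl)silyl]oxy}-2,2,6-trimethyl-3-(prop-1-en-2-yl)oct-6-enoic acid, via boron ketene acetal 5 (not isolated), via boryl carboxylate 6 (not isolated)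
Conditions: (4S,5S)-2-bromo-1,3-bis{[3,5-bis(trifluoromethyl)phenyl]sulfonyl}-4,5-diphenyl-1,3,2-diazaborolidine, Et3N, CH2Cl2, −78 → 4 °C; then H2O
Reagents that add atoms: (4S,5S)-2-bromo-1,3-bis{[3,5-bis(trifluoromethyl)phenyl]sulfonyl}-4,5-diphenyl-1,3,2-diazaborolidine, BrB1N(S(=O)(=O)c2cc(cc(c2)C(F)(F)F)C(F)(F)F)[C@@H](c2ccccc2)[C@H](c2ccccc2)N1S(=O)(=O)c1cc(cc(c1)C(F)(F)F)C(F)(F)F
Why: Enantioselective Ireland–Claisen rearrangement: soft enolization gives a tetrasubstituted boron ketene acetal (no enolate geometry to control), whose chair-like [3,3]-shift forms the congested C4–C5 bond and transposes the alkene into the isopropenyl group, the C2-symmetric sulfonamide ligand on boron differentiating the two mirror-image chair arrangements so that the new stereocenter is set by reagent control.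

Step 5
Reactants: 7 (3R,6Z)-8-{[tert-butyl(diphenyl)silyl]oxy}-2,2,6-trimethyl-3-(prop-1-en-2-yl)oct-6-enoic acid
Product: 8 (3R,6Z)-8-{[tert-butyl(diphenyl)silyl]oxy}-2,2,6-trimethyl-3-(prop-1-en-2-yl)oct-6-en-1-ol
Conditions: LiAlH4, THF, 0 °C → reflux
Reagents that add atoms: none
Why: LiAlH4 reduces the hindered α-quaternary acid to the neopentyl alcohol; the stereocenter is not adjacent to the carbonyl group and cannot epimerize.

Step 6
Reactants: 8 (3R,6Z)-8-{[tert-butyl(diphenyl)silyl]oxy}-2,2,6-trimethyl-3-(prop-1-en-2-yl)oct-6-en-1-ol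
Product: 9 (3R,6Z)-8-{[tert-butyl(diphenyl)silyl]oxy}-2,2,6-trimethyl-3-(prop-1-en-2-yl)oct-6-enal
Conditions: 1,1,1-triacetoxy-1,1-dihydro-1,2-benziodoxol-3(1H)-one (DMP), CH2Cl2, 0 → 23 °C
Reagents that add atoms: none
Why: Dess–Martin oxidation gives a non-enolizable aldehyde under neutral conditions that leave the alkenes and the silyl ether alone.

Step 7
Reactants: 9 (3R,6Z)-8-{[tert-butyl(diphenyl)silyl]oxy}-2,2,6-trimethyl-3-(prop-1-en-2-yl)oct-6-enal
Product: 10 tert-butyl{[(2Z,6R)-3,7,7-trimethyl-6-(prop-1-en-2-yl)non-2-en-8-yn-1-yl]oxy}diphenylsilane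
Conditions: dimethyl (1-diazo-2-oxopropyl)phosphonate, K2CO3, MeOH, 0 → 23 °C
Reagents that add atoms: dimethyl (1-diazo-2-oxopropyl)phosphonate, COP(=O)(OC)C(=[N+]=[N-])C(C)=O
Why: Seyferth–Gilbert homologation in its Ohira–Bestmann form adds the alkyne carbon C2 to the α-quaternary aldehyde, which has no enolizable position to suffer under the mild base.

Step 8
Reactants: 10 tert-butyl{[(2Z,6R)-3,7,7-trimethyl-6-(prop-1-en-2-yl)non-2-en-8-yn-1-yl]oxy}diphenylsilane
Product: 11 (5S,9R,10S)-11-{[tert-butyl(diphenyl)silyl]oxy}-9βH-drima-2,7-diene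
Conditions: [(t-Bu)2(2-biphenylyl)P]Au(NCMe)SbF6 (3 mol %), CH2Cl2, −20 → 23 °C
Reagents that add atoms: none
Why: The cationic monovalent gold complex binds the terminal alkyne, and the terminal carbon C1 of the isopropenyl group attacks the alkyne terminus C2 (6-endo-dig carbocyclization of the 1,5-enyne, closing ring A through the new C1–C2 bond) to give a vinylgold unit at C3 and a methyl-stabilized tertiary cation at C10; C9 of the Z-trisubstituted alkene captures this cation (6-endo-trig cation–olefin closure of ring B), loss of H7 from the C8 cation gives the Δ7 alkene, and the released proton cleaves the C3–Au bond to leave the Δ2 alkene. The closest known reaction type is the gold-catalysed 6-endo-dig cyclization of 1,5-enynes in which the tertiary cation is intercepted by a tethered nucleophile, as in alkyne-initiated polyene cyclization. C10 is set by C5: ring B closes through a chair in which the C5–C6 bond and the forming C10–C9 bond are both equatorial on ring A, so the C10 methyl ends up axial and anti to H5 (trans fusion); C9 is set by the alkene geometry, the Z-alkene placing C11 axial in that chair, on the α face opposite to the C10 methyl. The step needs endo attack, capture of the cation before proton loss, and endocyclic termination: quaternary C4 has no hydrogen for the shift that leads 1,5-enynes to bicyclo[3.1.0]hexenes and shields the internal alkyne carbon, the gem-dimethyl group and the chair closure make capture by the alkene fast, and the trisubstituted ring alkene is the more stable elimination product.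

Step 9
Reactants: 11 (5S,9R,10S)-11-{[tert-butyl(diphenyl)silyl]oxy}-9βH-drima-2,7-diene
Product: 12 (5S,9R,10S)-11-{[tert-butyl(diphenyl)silyl]oxy}-9βH-drim-7-ene
Conditions: H2 (1 atm), RhCl(PPh3)3 (10 mol %), benzene, 23 °C
Reagents that add atoms: none
Why: Homogeneous hydrogenation with RhCl(PPh3)3 should reduce the cis-disubstituted Δ2 alkene far faster than the hindered trisubstituted Δ7 alkene.

Step 10
Reactants: 12 (5S,9R,10S)-11-{[tert-butyl(diphenyl)silyl]oxy}-9βH-drim-7-ene
Product: 13 (5S,9R,10S)-9βH-drim-7-en-11-ol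
Conditions: Bu4NF, THF, 23 → 45 °C
Reagents that add atoms: none
Why: Fluoride cleaves the silyl ether without touching the alkene or the stereocenters.

Step 11
Reactants: 13 (5S,9R,10S)-9βH-drim-7-en-11-ol
Product: 14 (5S,9R,10S)-9βH-drim-7-en-11-al
Conditions: DMP, pyridine, CH2Cl2, 0 °C; used at once
Reagents that add atoms: none
Why: Buffered Dess–Martin oxidation gives the axial β,γ-unsaturated aldehyde without acid or base strong enough to enolize C9, and immediate use limits epimerization.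

Step 12
Reactants: 15 benzene-1,2,4-triol
Product: 16 1,2,4-tris(methoxymethoxy)benzene
Conditions: MeOCH2Cl, i-Pr2NEt, CH2Cl2, 0 → 23 °C, argon
Reagents that add atoms: chloromethyl methyl ether, COCCl
Why: Alkylation of the three phenols gives acetal ethers that later direct ortho-lithiation and come off with dilute acid.

Step 13
Reactants: 16 1,2,4-tris(methoxymethoxy)benzene
Product: 17 1-bromo-2,4,5-tris(methoxymethoxy)benzene
Conditions: NBS, DMF, 0 °C, dark
Reagents that add atoms: N-bromosuccinimide, O=C1CCC(=O)N1Br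
Why: Electrophilic aromatic bromination should occur at C5, para to one ether and ortho to another and less hindered than the position between two ethers.

Step 14
Reactants: 17 1-bromo-2,4,5-tris(methoxymethoxy)benzene
Product: 20 2,4,5-tris(methoxymethoxy)phenol, via aryllithium 18 (not isolated), via dimethyl arylboronate 19 (not isolated)
Conditions: n-BuLi, THF, −78 °C; B(OMe)3, −78 → 0 °C; H2O2, aq. NaOH, 0 °C
Reagents that add atoms: n-butyllithium, [Li]CCCC; trimethyl borate, COB(OC)OC; hydrogen peroxide, OO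
Why: Bromine–lithium exchange, borylation and oxidative 1,2-shift (ipso-hydroxylation) place the fourth oxygen as the only free phenol.

Step 15
Reactants: 20 2,4,5-tris(methoxymethoxy)phenol
Product: 21 triisopropyl[2,4,5-tris(methoxymethoxy)phenoxy]silane
Conditions: i-Pr3SiCl, imidazole, DMF, 23 °C
Reagents that add atoms: chloro(triisopropyl)silane, CC(C)[Si](Cl)(C(C)C)C(C)C
Why: Silylation marks the oxygen that will carry the sulfate with a bulky, non-directing group that fluoride removes in the presence of the acetal ethers.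

Step 16
Reactants: 21 triisopropyl[2,4,5-tris(methoxymethoxy)phenoxy]silane; 14 (5S,9R,10S)-9βH-drim-7-en-11-al
Product: 25 O-[(5S,9R,10S)-11-{2,3,6-tris(methoxymethoxy)-5-[(triisopropylsilyl)oxy]phenyl}-9βH-drim-7-en-11-yl] S-methyl carbonodithioate, via aryllithium 22 (not isolated), via lithium alkoxide 23 (not isolated), via lithium xanthate 24 (not isolated)
Conditions: 21, n-BuLi, THF, 0 °C; 14, −78 °C; CS2, −78 → 0 °C; MeI, 0 → 23 °C
Reagents that add atoms: n-butyllithium, [Li]CCCC; carbon disulfide, S=C=S; iodomethane, CI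
Why: Directed ortho-metalation between the two flanking acetal ethers, 1,2-addition of the aryllithium to the aldehyde and trapping of the alkoxide as its xanthate in one flask; the new C11 stereocenter is removed in the next step and need not be controlled.

Step 17
Reactants: 25 O-[(5S,9R,10S)-11-{2,3,6-tris(methoxymethoxy)-5-[(triisopropylsilyl)oxy]phenyl}-9βH-drim-7-en-11-yl] S-methyl carbonodithioate
Product: 26 triisopropyl{3-[(5S,9R,10S)-9βH-drim-7-en-11-yl]-2,4,5-tris(methoxymethoxy)phenoxy}silane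
Conditions: Bu3SnH, AIBN (cat.), toluene, 85 °C
Reagents that add atoms: none
Why: Barton–McCombie deoxygenation through a stabilized benzylic radical, under neutral conditions that leave the Δ7 alkene and C9 unchanged.

Step 18
Reactants: 26 triisopropyl{3-[(5S,9R,10S)-9βH-drim-7-en-11-yl]-2,4,5-tris(methoxymethoxy)phenoxy}silane
Product: 27 3-[(5S,9R,10S)-9βH-drim-7-en-11-yl]-2,4,5-tris(methoxymethoxy)phenol
Conditions: Bu4NF, AcOH, THF, 0 °C, argon
Reagents that add atoms: none
Why: Fluoride cleaves the aryl silyl ether selectively and frees the one phenol that is to be sulfated.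

Step 19
Reactants: 27 3-[(5S,9R,10S)-9βH-drim-7-en-11-yl]-2,4,5-tris(methoxymethoxy)phenol
Product: 28 3-[(5S,9R,10S)-9βH-drim-7-en-11-yl]-2,4,5-tris(methoxymethoxy)phenyl 2,2,2-trichloroethyl sulfate
Conditions: Cl3CCH2OSO2Cl, Et3N, DMAP (cat.), THF, 0 → 23 °C
Reagents that add atoms: 2,2,2-trichloroethyl sulfurochloridate, ClS(=O)(=O)OCC(Cl)(Cl)Cl
Why: Sulfonylation of the single free phenol gives a neutral, acid-stable sulfate diester, which fixes the position of the sulfate.

Step 20
Reactants: 28 3-[(5S,9R,10S)-9βH-drim-7-en-11-yl]-2,4,5-tris(methoxymethoxy)phenyl 2,2,2-trichloroethyl sulfate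
Product: 29 3-[(5S,9R,10S)-9βH-drim-7-en-11-yl]-2,4,5-trihydroxyphenyl 2,2,2-trichloroethyl sulfate
Conditions: HCl (0.5 M), MeOH, 0 → 23 °C, degassed
Reagents that add atoms: none
Why: Acid-catalysed acetal exchange with methanol removes the three acetal ethers while the sulfate diester is stable to acid, and the low temperature spares the Δ7 alkene.

Step 21
Reactants: 29 3-[(5S,9R,10S)-9βH-drim-7-en-11-yl]-2,4,5-trihydroxyphenyl 2,2,2-trichloroethyl sulfate
Product: 30 3-[(5S,9R,10S)-9βH-drim-7-en-11-yl]-2,4,5-trihydroxyphenyl hydrogen sulfate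
Conditions: Zn, HCO2NH4, MeOH, 23 °C, argon; then sulfonic acid resin (H form), MeOH, 0 °C
Reagents that add atoms: none
Why: Reductive β-elimination of the trichloroethyl group by zinc releases the sulfate monoester under near-neutral, reducing conditions that protect the oxidation-prone hydroquinone, and ion exchange gives the protonated form.

**Compound list**

1 | nerol, (2Z)-3,7-dimethylocta-2,6-dien-1-ol | CC(C)=CCC/C(C)=C\CO | starting material
2 | tert-butyl{[(2Z)-3,7-dimethylocta-2,6-dien-1-yl]oxy}diphenylsilane | CC(C)=CCC/C(C)=C\CO[Si](c1ccccc1)(c1ccccc1)C(C)(C)C | intermediate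
3 | (2E,6Z)-8-{[tert-butyl(diphenyl)silyl]oxy}-2,6-dimethylocta-2,6-dien-1-ol | OC/C(C)=C/CC/C(C)=C\CO[Si](c1ccccc1)(c1ccccc1)C(C)(C)C | intermediate
4 | (2E,6Z)-8-{[tert-butyl(diphenyl)silyl]oxy}-2,6-dimethylocta-2,6-dien-1-yl 2-methylpropanoate | CC(C)C(=O)OC/C(C)=C/CC/C(C)=C\CO[Si](c1ccccc1)(c1ccccc1)C(C)(C)C | intermediate
5 | boron ketene acetal of ester 4 with the (4S,5S)-1,3-bis{[3,5-bis(trifluoromethyl)phenyl]sulfonyl}-4,5-diphenyl-1,3,2-diazaborolidin-2-yl group on oxygen | CC(C)=C(OC/C(C)=C/CC/C(C)=C\CO[Si](c1ccccc1)(c1ccccc1)C(C)(C)C)OB1N(S(=O)(=O)c2cc(cc(c2)C(F)(F)F)C(F)(F)F)[C@@H](c2ccccc2)[C@H](c2ccccc2)N1S(=O)(=O)c1cc(cc(c1)C(F)(F)F)C(F)(F)F | intermediate (not isolated)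
6 | boryl carboxylate of acid 7 with the same (4S,5S)-diazaborolidin-2-yl group | O=C(OB1N(S(=O)(=O)c2cc(cc(c2)C(F)(F)F)C(F)(F)F)[C@@H](c2ccccc2)[C@H](c2ccccc2)N1S(=O)(=O)c1cc(cc(c1)C(F)(F)F)C(F)(F)F)C(C)(C)[C@H](CC/C(C)=C\CO[Si](c1ccccc1)(c1ccccc1)C(C)(C)C)C(C)=C | intermediate (not isolated)
7 | (3R,6Z)-8-{[tert-butyl(diphenyl)silyl]oxy}-2,2,6-trimethyl-3-(prop-1-en-2-yl)oct-6-enoic acid | OC(=O)C(C)(C)[C@H](CC/C(C)=C\CO[Si](c1ccccc1)(c1ccccc1)C(C)(C)C)C(C)=C | intermediate
8 | (3R,6Z)-8-{[tert-butyl(diphenyl)silyl]oxy}-2,2,6-trimethyl-3-(prop-1-en-2-yl)oct-6-en-1-ol | OCC(C)(C)[C@H](CC/C(C)=C\CO[Si](c1ccccc1)(c1ccccc1)C(C)(C)C)C(C)=C | intermediate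
9 | (3R,6Z)-8-{[tert-butyl(diphenyl)silyl]oxy}-2,2,6-trimethyl-3-(prop-1-en-2-yl)oct-6-enal | O=CC(C)(C)[C@H](CC/C(C)=C\CO[Si](c1ccccc1)(c1ccccc1)C(C)(C)C)C(C)=C | intermediate
10 | tert-butyl{[(2Z,6R)-3,7,7-trimethyl-6-(prop-1-en-2-yl)non-2-en-8-yn-1-yl]oxy}diphenylsilane | C#CC(C)(C)[C@H](CC/C(C)=C\CO[Si](c1ccccc1)(c1ccccc1)C(C)(C)C)C(C)=C | intermediate
11 | (5S,9R,10S)-11-{[tert-butyl(diphenyl)silyl]oxy}-9βH-drima-2,7-diene | CC1=CC[C@H]2C(C)(C)C=CC[C@]2(C)[C@@H]1CO[Si](c1ccccc1)(c1ccccc1)C(C)(C)C | intermediate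
12 | (5S,9R,10S)-11-{[tert-butyl(diphenyl)silyl]oxy}-9βH-drim-7-ene | CC1=CC[C@H]2C(C)(C)CCC[C@]2(C)[C@@H]1CO[Si](c1ccccc1)(c1ccccc1)C(C)(C)C | intermediate
13 | (5S,9R,10S)-9βH-drim-7-en-11-ol | CC1=CC[C@H]2C(C)(C)CCC[C@]2(C)[C@@H]1CO | intermediate
14 | (5S,9R,10S)-9βH-drim-7-en-11-al | CC1=CC[C@H]2C(C)(C)CCC[C@]2(C)[C@@H]1C=O | intermediate
15 | benzene-1,2,4-triol | Oc1ccc(O)c(O)c1 | starting material
16 | 1,2,4-tris(methoxymethoxy)benzene | COCOc1ccc(OCOC)c(OCOC)c1 | intermediate
17 | 1-bromo-2,4,5-tris(methoxymethoxy)benzene | COCOc1cc(OCOC)c(OCOC)cc1Br | intermediate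
18 | [2,4,5-tris(methoxymethoxy)phenyl]lithium | [Li]c1cc(OCOC)c(OCOC)cc1OCOC | intermediate (not isolated)
19 | dimethyl [2,4,5-tris(methoxymethoxy)phenyl]boronate | COCOc1cc(OCOC)c(OCOC)cc1B(OC)OC | intermediate (not isolated)
20 | 2,4,5-tris(methoxymethoxy)phenol | COCOc1cc(OCOC)c(OCOC)cc1O | intermediate
21 | triisopropyl[2,4,5-tris(methoxymethoxy)phenoxy]silane | COCOc1cc(OCOC)c(OCOC)cc1O[Si](C(C)C)(C(C)C)C(C)C | intermediate
22 | {2,3,6-tris(methoxymethoxy)-5-[(triisopropylsilyl)oxy]phenyl}lithium | COCOc1c([Li])c(OCOC)c(OCOC)cc1O[Si](C(C)C)(C(C)C)C(C)C | intermediate (not isolated)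
23 | lithium (5S,9R,10S)-11-{2,3,6-tris(methoxymethoxy)-5-[(triisopropylsilyl)oxy]phenyl}-9βH-drim-7-en-11-olate, both C11 epimers | CC1=CC[C@H]2C(C)(C)CCC[C@]2(C)[C@@H]1C(O[Li])c1c(OCOC)c(OCOC)cc(O[Si](C(C)C)(C(C)C)C(C)C)c1OCOC | intermediate (not isolated)
24 | lithium O-[(5S,9R,10S)-11-{2,3,6-tris(methoxymethoxy)-5-[(triisopropylsilyl)oxy]phenyl}-9βH-drim-7-en-11-yl] carbonodithioate | CC1=CC[C@H]2C(C)(C)CCC[C@]2(C)[C@@H]1C(OC(=S)S[Li])c1c(OCOC)c(OCOC)cc(O[Si](C(C)C)(C(C)C)C(C)C)c1OCOC | intermediate (not isolated)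
25 | O-[(5S,9R,10S)-11-{2,3,6-tris(methoxymethoxy)-5-[(triisopropylsilyl)oxy]phenyl}-9βH-drim-7-en-11-yl] S-methyl carbonodithioate, both C11 epimers | CC1=CC[C@H]2C(C)(C)CCC[C@]2(C)[C@@H]1C(OC(=S)SC)c1c(OCOC)c(OCOC)cc(O[Si](C(C)C)(C(C)C)C(C)C)c1OCOC | intermediate
26 | triisopropyl{3-[(5S,9R,10S)-9βH-drim-7-en-11-yl]-2,4,5-tris(methoxymethoxy)phenoxy}silane | CC1=CC[C@H]2C(C)(C)CCC[C@]2(C)[C@@H]1Cc1c(OCOC)c(OCOC)cc(O[Si](C(C)C)(C(C)C)C(C)C)c1OCOC | intermediate
27 | 3-[(5S,9R,10S)-9βH-drim-7-en-11-yl]-2,4,5-tris(methoxymethoxy)phenol | CC1=CC[C@H]2C(C)(C)CCC[C@]2(C)[C@@H]1Cc1c(OCOC)c(OCOC)cc(O)c1OCOC | intermediate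
28 | 3-[(5S,9R,10S)-9βH-drim-7-en-11-yl]-2,4,5-tris(methoxymethoxy)phenyl 2,2,2-trichloroethyl sulfate | CC1=CC[C@H]2C(C)(C)CCC[C@]2(C)[C@@H]1Cc1c(OCOC)c(OCOC)cc(OS(=O)(=O)OCC(Cl)(Cl)Cl)c1OCOC | intermediate
29 | 3-[(5S,9R,10S)-9βH-drim-7-en-11-yl]-2,4,5-trihydroxyphenyl 2,2,2-trichloroethyl sulfate | CC1=CC[C@H]2C(C)(C)CCC[C@]2(C)[C@@H]1Cc1c(O)c(O)cc(OS(=O)(=O)OCC(Cl)(Cl)Cl)c1O | intermediate
30 | 3-[(5S,9R,10S)-9βH-drim-7-en-11-yl]-2,4,5-trihydroxyphenyl hydrogen sulfate (CNP0445131.2) | CC1=CC[C@H]2C(C)(C)CCC[C@]2(C)[C@@H]1Cc1c(O)c(O)cc(OS(=O)(=O)O)c1O | target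

**Totals and risks**

Total step count: 21 (17 in the main line, 4 for the arene).
Longest linear sequence: 17 steps (steps 1–11 and 16–21, from nerol).

Steps most likely to fail:

Step 4. The α-branched ester may enolize incompletely with the bulky boron reagent, or the facial discrimination in the rearrangement may be low or reversed. Fallback: ester 4 is rearranged without chiral control as its silyl ketene acetal (LDA, Me3SiCl, THF, −78 → 60 °C) to the racemic (6Z)-8-{[tert-butyl(diphenyl)silyl]oxy}-2,2,6-trimethyl-3-(prop-1-en-2-yl)oct-6-enoic acid F1. This is resolved by crystallization with the appropriate enantiomer of 1-phenylethylamine to the 1-phenylethanaminium salt of the (3R)-acid F2, and acidification returns the route to acid 7.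

Step 8. The C10 cation may lose a proton before the second ring closes, the ring fusion may come out cis, or the final proton loss may give the exocyclic alkene. Fallback: aldehyde 9 is homologated by Wittig methoxymethylenation (Ph3P=CHOMe) to the enol ether tert-butyl{[(2Z,6R)-9-methoxy-3,7,7-trimethyl-6-(prop-1-en-2-yl)nona-2,8-dien-1-yl]oxy}diphenylsilane F3 and hydrolysed with mild acid to (4R,7Z)-9-{[tert-butyl(diphenyl)silyl]oxy}-3,3,7-trimethyl-4-(prop-1-en-2-yl)non-7-enal F4. MeAlCl2 in CH2Cl2 at −78 °C then starts the same two-ring cascade from the carbonyl group (Prins closure of C1–C2, then cation–olefin closure of C9–C10) and gives 11-{[tert-butyl(diphenyl)silyl]oxy}-9βH-drim-7-en-2-ol F5. Its S-methyl xanthate F6 is reduced with Bu3SnH (Barton–McCombie), which rejoins the route at 12 and makes step 9 unnecessary.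

Step 16. The basic, hindered aryllithium may enolize the axial aldehyde and epimerize C9, or add only slowly to the neopentyl-type carbonyl group. Fallback: alcohol 13 is converted into 11-iodo-9βH-drim-7-ene F7 (I2, PPh3, imidazole), and arene 21 is lithiated as in step 16 and quenched with iodine to [3-iodo-2,4,5-tris(methoxymethoxy)phenoxy]triisopropylsilane F8. F7 is turned by t-BuLi and 9-methoxy-9-borabicyclo[3.3.1]nonane into 9-(9βH-drim-7-en-11-yl)-9-borabicyclo[3.3.1]nonane F9 and coupled with F8 under Suzuki–Miyaura conditions (Pd(dppf)Cl2, K3PO4, DMF–H2O). This gives 26 directly and never places a carbonyl group next to C9.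

Further compounds
F1 | step 4 | racemic (6Z)-8-{[tert-butyl(diphenyl)silyl]oxy}-2,2,6-trimethyl-3-(prop-1-en-2-yl)oct-6-enoic acid | OC(=O)C(C)(C)C(CC/C(C)=C\CO[Si](c1ccccc1)(c1ccccc1)C(C)(C)C)C(C)=C
F2 | step 4 | 1-phenylethanaminium (3R,6Z)-8-{[tert-butyl(diphenyl)silyl]oxy}-2,2,6-trimethyl-3-(prop-1-en-2-yl)oct-6-enoate (the structure does not show the hand of the amine) | [O-]C(=O)C(C)(C)[C@H](CC/C(C)=C\CO[Si](c1ccccc1)(c1ccccc1)C(C)(C)C)C(C)=C.CC([NH3+])c1ccccc1
F3 | step 8 | tert-butyl{[(2Z,6R)-9-methoxy-3,7,7-trimethyl-6-(prop-1-en-2-yl)nona-2,8-dien-1-yl]oxy}diphenylsilane, enol ether E/Z mixture | COC=CC(C)(C)[C@H](CC/C(C)=C\CO[Si](c1ccccc1)(c1ccccc1)C(C)(C)C)C(C)=C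
F4 | step 8 | (4R,7Z)-9-{[tert-butyl(diphenyl)silyl]oxy}-3,3,7-trimethyl-4-(prop-1-en-2-yl)non-7-enal | O=CCC(C)(C)[C@H](CC/C(C)=C\CO[Si](c1ccccc1)(c1ccccc1)C(C)(C)C)C(C)=C
F5 | step 8 | 11-{[tert-butyl(diphenyl)silyl]oxy}-9βH-drim-7-en-2-ol (5α-H, 10β-CH3) | CC1=CC[C@H]2C(C)(C)CC(O)C[C@]2(C)[C@@H]1CO[Si](c1ccccc1)(c1ccccc1)C(C)(C)C
F6 | step 8 | O-(11-{[tert-butyl(diphenyl)silyl]oxy}-9βH-drim-7-en-2-yl) S-methyl carbonodithioate | CC1=CC[C@H]2C(C)(C)CC(OC(=S)SC)C[C@]2(C)[C@@H]1CO[Si](c1ccccc1)(c1ccccc1)C(C)(C)C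
F7 | step 16 | 11-iodo-9βH-drim-7-ene (5α-H, 10β-CH3) | CC1=CC[C@H]2C(C)(C)CCC[C@]2(C)[C@@H]1CI
F8 | step 16 | [3-iodo-2,4,5-tris(methoxymethoxy)phenoxy]triisopropylsilane | COCOc1c(I)c(OCOC)c(OCOC)cc1O[Si](C(C)C)(C(C)C)C(C)C
F9 | step 16 | 9-(9βH-drim-7-en-11-yl)-9-borabicyclo[3.3.1]nonane (5α-H, 10β-CH3) | CC1=CC[C@H]2C(C)(C)CCC[C@]2(C)[C@@H]1CB1C2CCCC1CCC2
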